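**Retrosynthetic overview**

- Target: a trans-fused daucane (bicyclo[5.3.0]decane). Numbering: C1 = CH3-bearing ring-fusion carbon, C2/C3 = ring CH2, C4 = C(OH)iPr, C5 = ring-fusion CH, C6 = CH–O-ester, C7 = C=O, C8 = C(CH3)OH, C9 = CHOH, C10 = CH2. End game: 8α,9α-cis-diol by OsO4 on the Δ8-7-enone, C6 ester by acylation, C7=O by allylic oxidation.
- Key disconnection (cycloheptene ring, formed second): C1–C10 and C8=C9 in one operation. This is a photoredox radical–polar crossover (5+2) annulation in which CH2=CH–PPh3+ is inserted between a tertiary C1 radical (from a tert-alkyl caesium oxalate) and a C8 methyl ketone (Giese addition, then intramolecular Wittig).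
- Enabling feature: in the seven-membered ring the quaternary, methyl-bearing C1 is joined through the two-carbon bridge C10H2–C9 to C8, a methyl carbinol. The C8/C9 cis-diol is the retron of a C8=C9 alkene, so C1 (radical) and C8 (ketone) are the two ends of the five-carbon unit C1–C5–C6–C7–C8.
- C6–C7–C8 comes from a D-proline-catalysed anti-aldol of hydroxyacetone with a cyclopentanecarbaldehyde (sets C6; C7 is a sacrificial stereocentre), the diol masked as an acetonide.
- Cyclopentane ring (formed first) from the chiral pool: (S)-terpinen-4-ol supplies C4; ozonolysis and intramolecular aldol (ring contraction 6 → 5) also deliver the C1 tertiary alcohol used as radical precursor.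

Key step: step 7

Remark on names: daucane locants are used for all intermediates; β is the face that carries CH3-15 on C1 in the target, α the opposite face.
Assumption: (S)-(+)-terpinen-4-ol is used enantiopure (commercial material may need enantiomeric enrichment).
Assumption: compounds 4 and 6–9 are drawn as the 1β-hydroxy epimers; the C1 epimers would serve equally, because C1 is planarised in step 7.

**Step 1**
Reactants: 1 (S)-(+)-terpinen-4-ol [(1S)-4-methyl-1-(propan-2-yl)cyclohex-3-en-1-ol]
Product: 2 (S)-terpinen-4-ol triethylsilyl ether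
Conditions: TESOTf, 2,6-lutidine, CH2Cl2, −78 to 0 °C
Reagents that add atoms: triethylsilyl trifluoromethanesulfonate, CC[Si](CC)(CC)OS(=O)(=O)C(F)(F)F
Why: Silylation of the hindered tertiary alcohol with a silyl triflate is standard, protects the later C4–OH against retro-aldol cleavage and acylation, and does not touch the stereocentre.

**Step 2**
Reactants: 2 (S)-terpinen-4-ol triethylsilyl ether
Product: 3 (3S)-6-oxo-3-(propan-2-yl)-3-(triethylsilyloxy)heptanal
Conditions: O3, CH2Cl2/MeOH, −78 °C; then PPh3, −78 °C to rt
Reagents that add atoms: ozone, [O-][O+]=O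
Why: Ozonolysis of the trisubstituted ring alkene with reductive work-up should give the 1,6-keto aldehyde (used crude) with the quaternary carbinol centre (later C4) unchanged.

**Step 3**
Reactants: 3 (3S)-6-oxo-3-(propan-2-yl)-3-(triethylsilyloxy)heptanal
Product: 4 2β-hydroxy-2α-methyl-5α-(propan-2-yl)-5β-(triethylsilyloxy)cyclopentane-1β-carbaldehyde (ring carbons = C5, C1, C2, C3, C4 of the daucane; CHO = C6; 5α-H)
Conditions: D-proline (20 mol %), DMSO, rt
Reagents that add atoms: none
Why: Enamine-mediated intramolecular aldol addition (5-enolexo, aldehyde donor, methyl ketone acceptor) should close the cyclopentane through C1–C5 and stop at the β-hydroxy aldehyde; C5, being α to the aldehyde, can equilibrate through the enamine to the isomer with the formyl group trans to the isopropyl group (5α-H), and the configuration at C1 is without consequence.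

**Step 4**
Reactants: 4 the aldol aldehyde of step 3; 5 hydroxyacetone (1-hydroxypropan-2-one)
Product: 6 (3R,4R)-3,4-dihydroxy-4-[2β-hydroxy-2α-methyl-5α-(propan-2-yl)-5β-(triethylsilyloxy)cyclopent-1β-yl]butan-2-one (6R,7R in daucane locants; anti-diol)
Conditions: 5 (excess), D-proline (30 mol %), DMSO, rt
Reagents that add atoms: none
Why: The proline-catalysed direct aldol addition of hydroxyacetone reacts regioselectively through the hydroxylated enamine carbon and gives anti-1,2-diols with α-branched aldehydes, so it should form C6–C7 under catalyst control, D-proline giving the (6R,7R) diol, while C5 is fixed once the aldehyde is consumed.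

**Step 5**
Reactants: 6 the anti-diol methyl ketone
Product: 7 the 6,7-O-isopropylidene derivative of 6 (cis-4,5-disubstituted 2,2-dimethyl-1,3-dioxolane; tertiary C1–OH free)
Conditions: 2,2-dimethoxypropane, PPTS (cat.), CH2Cl2, rt
Reagents that add atoms: 2,2-dimethoxypropane, COC(C)(C)OC
Why: Acid-catalysed transketalisation protects the vicinal diol as the cis-dioxolane, removes both acidic O–H groups before the ylide chemistry and leaves the hindered tertiary C1–OH as the only free hydroxyl.

**Step 6**
Reactants: 7 the acetonide
Product: 9 caesium oxalate of the tertiary C1 alcohol of 7, via methyl oxalate diester 8 (not isolated)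
Conditions: ClC(O)CO2Me, Et3N, DMAP (cat.), CH2Cl2, 0 °C to rt; then CsOH·H2O (1.0 equiv), THF/H2O, rt
Reagents that add atoms: methyl chlorooxoacetate, COC(=O)C(=O)Cl; caesium hydroxide, [Cs+].[OH-]
Why: Acylation of a tertiary alcohol with methyl chlorooxoacetate followed by selective saponification of the more electrophilic methyl ester is the standard preparation of bench-stable tert-alkyl caesium oxalates, the precursors of tertiary radicals under photoredox conditions.

**Step 7**
Reactants: 9 the caesium oxalate; 10 vinyltriphenylphosphonium bromide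
Product: 12 6α,7α-(isopropylidenedioxy)-4β-(triethylsilyloxy)-5αH-dauc-8-ene (trans-fused, 1β-CH3), via phosphonium ylide 11 (not isolated)
Conditions: Ir[dF(CF3)ppy]2(dtbbpy)PF6 (2 mol %), DMSO, 4 Å MS, 450 nm LEDs, 25–40 °C, no added base
Reagents that add atoms: none
Why: Proposed new method: oxidation of the tert-alkyl oxalate by the excited Ir(III) catalyst releases two CO2 and the planar tertiary C1 radical, which adds (Giese) to the CH2 terminus of the vinylphosphonium salt to form C1–C10; the α-phosphonio radical is reduced by Ir(II) to the non-stabilised ylide 11 (redox- and charge-neutral radical–polar crossover), and 11 olefinates the C8 methyl ketone intramolecularly to form C8=C9 and Ph3PO. The closest known reactions are the Giese additions of tertiary radicals from caesium oxalates to electron-poor alkenes and the photoredox conjunctive olefination, in which alkyl radicals add to vinylphosphonium salts and the resulting ylides olefinate carbonyl compounds intermolecularly; new here is the intramolecular, ring-forming version with a ketone, a formal (5+2) annulation. The cycloheptene is closed by a seven-membered ylide–carbonyl (oxaphosphetane) cyclisation between the trans-disposed C10 and C6 arms of the cyclopentane, and the cis-dioxolane holds C5 and C8 on the same side, which should favour closure. The only stereocentre formed is C1: the acceptor should approach the radical anti to the branched vicinal C5 substituent, giving C10 α and CH3 β (trans ring fusion) whatever the C1 configuration of 9. The step needs radical addition to the phosphonium alkene rather than reduction of the radical, and Wittig closure rather than proton transfer; the ylide (conjugate acid pKa about 22 in DMSO) is too weak a base to enolise the methyl ketone, C5, C6 and C7 carry no acidifying carbonyl in 9, and the ketone is the only electrophile within reach.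

**Step 8**
Reactants: 12 the tricyclic alkene
Product: 13 5αH-dauc-8-ene-4β,6α,7α-triol
Conditions: 1 M HCl (aq.), THF, rt
Reagents that add atoms: none
Why: Acid hydrolysis should remove the acetonide and the tertiary triethylsilyl ether in one operation without touching a stereocentre, setting free the allylic C7–OH for selective oxidation.

**Step 9**
Reactants: 13 the triol
Product: 14 4β,6α-dihydroxy-5αH-dauc-8-en-7-one
Conditions: activated MnO2 (excess), CH2Cl2, rt
Reagents that add atoms: none
Why: Activated manganese dioxide oxidises the allylic secondary alcohol at C7 chemoselectively to the conjugated enone, leaves the saturated secondary C6–OH and the tertiary C4–OH untouched, and erases the sacrificial C7 stereocentre.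

**Step 10**
Reactants: 14 the hydroxy enone; 15 4-(benzyloxy)benzoyl chloride
Product: 16 6α-[4-(benzyloxy)benzoyloxy]-4β-hydroxy-5αH-dauc-8-en-7-one
Conditions: pyridine, DMAP (cat.), CH2Cl2, 0 °C to rt
Reagents that add atoms: none
Why: Nucleophile-catalysed acylation should take place at the only secondary hydroxyl (C6) with retention, the tertiary C4–OH being inert under these conditions.

**Step 11**
Reactants: 16 the enone ester
Product: 17 6α-[4-(benzyloxy)benzoyloxy]-4β,8α,9α-trihydroxy-5αH-daucan-7-one
Conditions: OsO4 (5 mol %), NMO, citric acid, t-BuOH/H2O, rt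
Reagents that add atoms: N-methylmorpholine N-oxide, C[N+]1([O-])CCOCC1; water, O
Why: Catalytic osmium tetroxide cis-dihydroxylation (Upjohn conditions, citric acid for the electron-poor alkene) should add both hydroxyls suprafacially to C8=C9 from the α-face, opposite the axial C15 methyl on C1 that shields the β-face, which sets the 8α- and 9α-carbinol centres together.

**Step 12**
Reactants: 17 the benzyl-protected triol
Product: 18 4β,8α,9α-trihydroxy-6α-(4-hydroxybenzoyloxy)-5αH-daucan-7-one (target, CNP0241001.1)
Conditions: H2 (1 atm), 10% Pd/C, EtOAc, rt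
Reagents that add atoms: none
Why: Hydrogenolysis of the benzyl aryl ether should liberate the phenol under neutral conditions that leave the ester, the ketone and all carbinol centres untouched.

**Compound list**

1 | (S)-(+)-terpinen-4-ol | CC(C)[C@]1(O)CCC(C)=CC1 | starting material
2 | (S)-terpinen-4-ol triethylsilyl ether | CC(C)[C@]1(O[Si](CC)(CC)CC)CCC(C)=CC1 | intermediate
3 | (3S)-6-oxo-3-(propan-2-yl)-3-(triethylsilyloxy)heptanal | CC(C)[C@](CC=O)(O[Si](CC)(CC)CC)CCC(C)=O | intermediate
4 | 2β-hydroxy-2α-methyl-5α-(propan-2-yl)-5β-(triethylsilyloxy)cyclopentane-1β-carbaldehyde | CC(C)[C@]1(O[Si](CC)(CC)CC)CC[C@@](C)(O)[C@H]1C=O | intermediate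
5 | hydroxyacetone | CC(=O)CO | starting material
6 | (3R,4R)-3,4-dihydroxy-4-[2β-hydroxy-2α-methyl-5α-(propan-2-yl)-5β-(triethylsilyloxy)cyclopent-1β-yl]butan-2-one | CC(C)[C@]1(O[Si](CC)(CC)CC)CC[C@@](C)(O)[C@H]1[C@@H](O)[C@@H](O)C(C)=O | intermediate
7 | 6,7-O-isopropylidene derivative of 6 (cis-dioxolane, free tertiary C1–OH) | CC(C)[C@]1(O[Si](CC)(CC)CC)CC[C@@](C)(O)[C@H]1[C@H]2OC(C)(C)O[C@H]2C(C)=O | intermediate
8 | methyl oxalate diester of 7 (at C1–O) | CC(C)[C@]1(O[Si](CC)(CC)CC)CC[C@@](C)(OC(=O)C(=O)OC)[C@H]1[C@H]2OC(C)(C)O[C@H]2C(C)=O | intermediate (not isolated)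
9 | caesium oxalate of 7 (at C1–O) | CC(C)[C@]1(O[Si](CC)(CC)CC)CC[C@@](C)(OC(=O)C(=O)[O-])[C@H]1[C@H]2OC(C)(C)O[C@H]2C(C)=O.[Cs+] | intermediate
10 | vinyltriphenylphosphonium bromide | C=C[P+](c1ccccc1)(c1ccccc1)c1ccccc1.[Br-] | starting material
11 | phosphonium ylide (C1–CH2–CH=PPh3, C10 α on C1) | CC(C)[C@]1(O[Si](CC)(CC)CC)CC[C@](C)(CC=P(c3ccccc3)(c4ccccc4)c5ccccc5)[C@H]1[C@H]2OC(C)(C)O[C@H]2C(C)=O | intermediate (not isolated)
12 | 6α,7α-(isopropylidenedioxy)-4β-(triethylsilyloxy)-5αH-dauc-8-ene | CC(C)[C@]1(O[Si](CC)(CC)CC)CC[C@]2(C)CC=C(C)[C@@H]3OC(C)(C)O[C@@H]3[C@H]21 | intermediate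
13 | 5αH-dauc-8-ene-4β,6α,7α-triol | CC(C)[C@]1(O)CC[C@]2(C)CC=C(C)[C@H](O)[C@H](O)[C@H]21 | intermediate
14 | 4β,6α-dihydroxy-5αH-dauc-8-en-7-one | CC(C)[C@]1(O)CC[C@]2(C)CC=C(C)C(=O)[C@H](O)[C@H]21 | intermediate
15 | 4-(benzyloxy)benzoyl chloride | O=C(Cl)c1ccc(OCc2ccccc2)cc1 | starting material
16 | 6α-[4-(benzyloxy)benzoyloxy]-4β-hydroxy-5αH-dauc-8-en-7-one | CC(C)[C@]1(O)CC[C@]2(C)CC=C(C)C(=O)[C@H](OC(=O)c3ccc(OCc4ccccc4)cc3)[C@H]21 | intermediate
17 | 6α-[4-(benzyloxy)benzoyloxy]-4β,8α,9α-trihydroxy-5αH-daucan-7-one | CC(C)[C@]1(O)CC[C@]2(C)C[C@H](O)[C@](C)(O)C(=O)[C@H](OC(=O)c3ccc(OCc4ccccc4)cc3)[C@H]21 | intermediate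
18 | 4β,8α,9α-trihydroxy-6α-(4-hydroxybenzoyloxy)-5αH-daucan-7-one | CC(C)[C@]1(O)CC[C@]2(C)C[C@H](O)[C@](C)(O)C(=O)[C@H](OC(=O)c3ccc(O)cc3)[C@H]21 | target

Total step count: 12. Longest linear sequence: 12 steps (1 to 18).

**Steps most likely to fail**

Step 7 (proposed new method). What may go wrong: the ylide is protonated by adventitious water or by phosphonium C–H before it closes the seven-membered ring, the α-phosphonio radical is reduced too slowly and adds to more 10, or the radical addition is not face-selective at C1. Fallback with known chemistry, from 9 back to 12: the same photoredox decarboxylation of 9 is run with vinylboronic acid pinacol ester and water as proton source (radical addition, reduction and protonation) to give the alkylboronate F1. Oxidation with NaBO3·4H2O in THF/H2O gives the primary alcohol F2, and Dess–Martin oxidation gives the keto aldehyde F3. Intramolecular McMurry coupling (TiCl3(DME)1.5, Zn–Cu, DME, reflux, high dilution) then closes C8=C9 and returns to 12.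

Step 3. What may go wrong: the β-hydroxy aldehyde dehydrates to the conjugated enal or reopens by retro-aldol reaction, and C5 does not settle in the wanted configuration. Fallback, from 3 back to 4: the aldol is driven deliberately to the conjugated enal F4 (piperidine, AcOH, toluene, 80 °C). Weitz–Scheffer epoxidation (H2O2, NaOH, MeOH, 0 °C) gives the epoxy aldehyde F5, whose configuration is immaterial. Reductive opening of the Cα–O bond of the α,β-epoxy carbonyl unit (PhSeSePh, NaBH4, AcOH, EtOH) returns the β-hydroxy aldehyde 4 after equilibration at C5; its C1 epimer would serve equally.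

Step 4. What may go wrong: slow addition to an aldehyde flanked by two fully substituted carbons, mismatched double diastereoselection, or elimination of the β-oxygen substituents through the enamine. Fallback, from 4 back to 7: reagent-controlled anti-α-hydroxyallylation with the diisopropyl tartrate ester of (E)-γ-[(cyclohexyloxy)dimethylsilyl]allylboronic acid (tartrate enantiomer chosen for 6R; toluene, −78 °C) gives the anti β-hydroxy allylsilane F6. Tamao–Fleming oxidation (H2O2, KF, KHCO3, THF/MeOH) gives the anti vinyl diol F7, and 2,2-dimethoxypropane/PPTS gives the vinyl dioxolane F8. Wacker oxidation (PdCl2, CuCl, O2, DMF/H2O) of the terminal vinyl group gives the methyl ketone 7.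

**Further compounds**

F1 | step 7 | alkylboronate (C1–CH2CH2–Bpin) | CC(C)[C@]1(O[Si](CC)(CC)CC)CC[C@](C)(CCB2OC(C)(C)C(C)(C)O2)[C@H]1[C@H]3OC(C)(C)O[C@H]3C(C)=O
F2 | step 7 | primary alcohol (C1–CH2CH2OH) | CC(C)[C@]1(O[Si](CC)(CC)CC)CC[C@](C)(CCO)[C@H]1[C@H]2OC(C)(C)O[C@H]2C(C)=O
F3 | step 7 | keto aldehyde (C1–CH2CHO) | CC(C)[C@]1(O[Si](CC)(CC)CC)CC[C@](C)(CC=O)[C@H]1[C@H]2OC(C)(C)O[C@H]2C(C)=O
F4 | step 3 | (5R)-2-methyl-5-(propan-2-yl)-5-(triethylsilyloxy)cyclopent-1-ene-1-carbaldehyde | CC(C)[C@]1(O[Si](CC)(CC)CC)CCC(C)=C1C=O
F5 | step 3 | 1,5-epoxy aldehyde (β-epoxide of F4) | CC(C)[C@]1(O[Si](CC)(CC)CC)CC[C@@]2(C)O[C@@]12C=O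
F6 | step 4 | anti β-hydroxy allylsilane | CC(C)[C@]1(O[Si](CC)(CC)CC)CC[C@@](C)(O)[C@H]1[C@@H](O)[C@@H]([Si](C)(C)OC2CCCCC2)C=C
F7 | step 4 | anti vinyl diol | CC(C)[C@]1(O[Si](CC)(CC)CC)CC[C@@](C)(O)[C@H]1[C@@H](O)[C@@H](O)C=C
F8 | step 4 | vinyl dioxolane | CC(C)[C@]1(O[Si](CC)(CC)CC)CC[C@@](C)(O)[C@H]1[C@H]2OC(C)(C)O[C@H]2C=C
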